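**Retrosynthetic overview**
- The C15 acid comes from a terminal vinyl group (hydroboration, then oxidation); the C19 ester comes from the C19 alcohol and bought (R)-2-methylbutanoic acid.
- The exocyclic C8=CH2 comes from a C8 ketone (Wittig); the C3–H and C12–H bonds come from two secondary alcohols removed together by radical deoxygenation.
- Key disconnection C12–C13: a reagent-controlled (E)-crotylboration of a decalin C12 aldehyde joins the ring fragment to a four-carbon fragment (trans-but-2-ene) and sets C13.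
- The keto aldehyde comes from double ozonolysis of 19-O-silylated andrographolide.
- Ring order: no ring is built; the trans-decalin (rings A and B, with C4, C5, C9 and C10 already correct) is taken intact from andrographolide.

Assumption: andrographolide, trans-but-2-ene, (−)-Ipc2BOMe and (R)-2-methylbutanoic acid (≥98% ee) are bought as such; labdane numbering (C1–C20) is used, and the descriptors are CIP descriptors of the SMILES shown.

**Step 1**
Reactants: 1 andrographolide
Product: 2 19-O-(tert-butyldiphenylsilyl)andrographolide (C3-OH and C14-OH free)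
Conditions: TBDPSCl (1.15 equiv), imidazole (2.5 equiv), DMF, 0 °C → rt
Reagents that add atoms: tert-butyl(chloro)diphenylsilane, CC(C)(C)[Si](Cl)(c1ccccc1)c1ccccc1
Why: Selective silyl ether formation, in which the bulky chlorosilane reacts only with the primary C19 hydroxyl and leaves the secondary C3 and C14 hydroxyls free; no stereocentre is touched.

**Step 2**
Reactants: 2 19-O-(tert-butyldiphenylsilyl)andrographolide
Product: 4 19-(tert-butyldiphenylsilyloxy)-3-hydroxy-8-oxo-13,14,15,16,17-pentanor-ent-labdan-12-al (keto aldehyde; ring stereocentres as in 1), via bis-ozonide 3 (not isolated)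
Conditions: O3, CH2Cl2, −78 °C; then PPh3 (2.5 equiv), −78 °C → rt; used crude
Reagents that add atoms: ozone, [O-][O+]=O
Why: Ozonolysis with reductive work-up cleaves both C=C bonds, excising C13–C16 and C17 to unmask the C12 aldehyde and leaving C8 as a ketone; C4, C5, C9 and C10 are untouched, and C9, now α to the ketone, already carries its side chain in the stable equatorial position.

**Step 3**
Reactants: 4 keto aldehyde; 5 trans-but-2-ene
Product: 7 (12R,13S)-19-(tert-butyldiphenylsilyloxy)-3,12-dihydroxy-17-nor-ent-labd-14-en-8-one (12,13-anti homoallylic alcohol), via diisopinocampheylborinate 6 (not isolated)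
Conditions: 5 (excess), KOtBu, n-BuLi, THF, −78 → −45 °C; (−)-Ipc2BOMe (2.2 equiv), −78 °C; BF3·OEt2, −78 °C; 4, −78 °C, 4 h; then 3 M NaOH, 30% H2O2, 0 °C → rt
Reagents that add atoms: none
Why: Brown asymmetric crotylboration (a carbonyl allylation) joins the two fragments through a closed chair transition state, in which the (E)-crotyl geometry gives the 12,13-anti product and the Ipc groups derived from (+)-α-pinene select the aldehyde face so that C13 forms as S (the 13R methyl centre of the target once C12 loses its oxygen), while the hindered ketone and the free C3-OH do not compete at −78 °C.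

**Step 4**
Reactants: 7 (12R,13S)-3,12-diol ketone
Product: 8 3,12-bis-O-(imidazol-1-ylcarbonothioyl) derivative of 7
Conditions: 1,1′-thiocarbonyldiimidazole (4 equiv), DMAP (0.5 equiv), ClCH2CH2Cl, 70 °C
Reagents that add atoms: 1,1′-thiocarbonyldiimidazole, S=C(n1ccnc1)n1ccnc1
Why: Thioacylation under neutral conditions converts both secondary alcohols into radical-labile thiocarbonyl esters without enolising the ketone or disturbing C12 and C13.

**Step 5**
Reactants: 8 bis(thiocarbonylimidazolide)
Product: 9 (13R)-19-(tert-butyldiphenylsilyloxy)-17-nor-ent-labd-14-en-8-one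
Conditions: Bu3SnH (5 equiv, 0.5 M), AIBN (0.2 equiv), toluene, 90 °C
Reagents that add atoms: none
Why: Barton–McCombie radical deoxygenation replaces both C–O bonds by C–H; with Bu3SnH kept at 0.5 M, hydrogen transfer to the C12 radical is much faster than the slow 3-exo closure of a but-3-enyl radical, so the vinyl group and C13 survive (its descriptor changes from S to R only because C12 loses CIP priority).

**Step 6**
Reactants: 9 C8 ketone
Product: 10 (13R)-19-(tert-butyldiphenylsilyloxy)-ent-labda-8(17),14-diene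
Conditions: Ph3PCH3Br (4 equiv), KOtBu (3.8 equiv), toluene, rt → 90 °C
Reagents that add atoms: methyltriphenylphosphonium bromide, C[P+](c1ccccc1)(c1ccccc1)c1ccccc1.[Br-]
Why: Wittig methylenation rebuilds the exocyclic 8(17)-alkene, any base-induced equilibration at C9 favours the natural equatorial side chain, and the step is run before the base-sensitive chiral ester is installed.

**Step 7**
Reactants: 10 silyl ether diene
Product: 11 (13R)-ent-labda-8(17),14-dien-19-ol
Conditions: Bu4NF (3 equiv), THF, 50 °C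
Reagents that add atoms: none
Why: Fluoride-mediated desilylation releases the neopentyl C19 alcohol; the rest of the molecule is a hydrocarbon diene that is inert to Bu4NF.

**Step 8**
Reactants: 11 (13R)-ent-labda-8(17),14-dien-19-ol; 12 (R)-2-methylbutanoic acid
Product: 13 (13R)-ent-labda-8(17),14-dien-19-yl (2R)-2-methylbutanoate
Conditions: 12 (1.5 equiv), DCC (1.6 equiv), DMAP (0.2 equiv), CH2Cl2, 0 °C → rt
Reagents that add atoms: none
Why: Steglich esterification acylates the C19 hydroxyl; the C2′ stereocentre is brought in with the enantiopure acid, whose simple α-alkyl centre is not racemised by carbodiimide/DMAP activation at 0 °C to rt.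

**Step 9**
Reactants: 13 diene ester
Product: 15 (13R)-15-hydroxy-ent-labd-8(17)-en-19-yl (2R)-2-methylbutanoate, via alkyldisiamylborane 14 (not isolated)
Conditions: Sia2BH (1.5 equiv, from BH3·THF and 2-methylbut-2-ene), THF, 0 °C, 2 h; then 30% H2O2, 3 M aq NaOAc, 0 °C → rt
Reagents that add atoms: hydrogen peroxide, OO
Why: Hydroboration–oxidation, in which bulky disiamylborane adds anti-Markovnikov to the monosubstituted vinyl group far faster than to the hindered 1,1-disubstituted exocyclic alkene and does not reduce esters, while the acetate-buffered peroxide work-up leaves the ester and its α-centre intact.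

**Step 10**
Reactants: 15 primary alcohol
Product: 17 (13R)-19-[(2R)-2-methylbutanoyloxy]-ent-labd-8(17)-en-15-oic acid (the target), via aldehyde 16 (not isolated)
Conditions: TEMPO (0.2 equiv), PhI(OAc)2 (2.5 equiv), MeCN/H2O (1:1), rt
Reagents that add atoms: water, O
Why: TEMPO/PhI(OAc)2 oxidation in aqueous acetonitrile takes the primary alcohol through the aldehyde and its hydrate to the carboxylic acid under near-neutral conditions that leave the alkene, the ester and all stereocentres unchanged.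

**Compound list**
1 | andrographolide | C=C1CC[C@@H]2[C@](C)(CO)[C@H](O)CC[C@@]2(C)[C@@H]1C/C=C1/C(=O)OC[C@H]1O | starting material
2 | 19-O-(tert-butyldiphenylsilyl)andrographolide | C=C1CC[C@@H]2[C@](C)(CO[Si](c3ccccc3)(c3ccccc3)C(C)(C)C)[C@H](O)CC[C@@]2(C)[C@@H]1C/C=C1/C(=O)OC[C@H]1O | intermediate
3 | bis-ozonide of 2 (1,2,4-trioxolanes across C8/C17 and C12/C13; mixture at the new acetal carbons) | C1OC2(OO1)CC[C@@H]3[C@](C)(CO[Si](c4ccccc4)(c4ccccc4)C(C)(C)C)[C@H](O)CC[C@@]3(C)[C@@H]2CC5OOC6(O5)C(=O)OC[C@H]6O | intermediate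
4 | 19-(tert-butyldiphenylsilyloxy)-3-hydroxy-8-oxo-13,14,15,16,17-pentanor-ent-labdan-12-al (ring stereocentres as in 1) | O=C1CC[C@@H]2[C@](C)(CO[Si](c3ccccc3)(c3ccccc3)C(C)(C)C)[C@H](O)CC[C@@]2(C)[C@@H]1CC=O | intermediate
5 | trans-but-2-ene | C/C=C/C | starting material
6 | C12 diisopinocampheylborinate of 7 (Ipc groups from (+)-α-pinene) | O=C1CC[C@@H]2[C@](C)(CO[Si](c3ccccc3)(c3ccccc3)C(C)(C)C)[C@H](O)CC[C@@]2(C)[C@@H]1C[C@@H](OB([C@@H]3C[C@@H]4C[C@H]([C@H]3C)C4(C)C)[C@@H]3C[C@@H]4C[C@H]([C@H]3C)C4(C)C)[C@@H](C)C=C | intermediate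
7 | (12R,13S)-19-(tert-butyldiphenylsilyloxy)-3,12-dihydroxy-17-nor-ent-labd-14-en-8-one | O=C1CC[C@@H]2[C@](C)(CO[Si](c3ccccc3)(c3ccccc3)C(C)(C)C)[C@H](O)CC[C@@]2(C)[C@@H]1C[C@@H](O)[C@@H](C)C=C | intermediate
8 | 3,12-bis-O-(imidazol-1-ylcarbonothioyl) derivative of 7 | O=C1CC[C@@H]2[C@](C)(CO[Si](c3ccccc3)(c3ccccc3)C(C)(C)C)[C@H](OC(=S)n3ccnc3)CC[C@@]2(C)[C@@H]1C[C@@H](OC(=S)n1ccnc1)[C@@H](C)C=C | intermediate
9 | (13R)-19-(tert-butyldiphenylsilyloxy)-17-nor-ent-labd-14-en-8-one | O=C1CC[C@@H]2[C@](C)(CO[Si](c3ccccc3)(c3ccccc3)C(C)(C)C)CCC[C@@]2(C)[C@@H]1CC[C@@H](C)C=C | intermediate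
10 | (13R)-19-(tert-butyldiphenylsilyloxy)-ent-labda-8(17),14-diene | C=C1CC[C@@H]2[C@](C)(CO[Si](c3ccccc3)(c3ccccc3)C(C)(C)C)CCC[C@@]2(C)[C@@H]1CC[C@@H](C)C=C | intermediate
11 | (13R)-ent-labda-8(17),14-dien-19-ol | C=C1CC[C@@H]2[C@](C)(CO)CCC[C@@]2(C)[C@@H]1CC[C@@H](C)C=C | intermediate
12 | (R)-2-methylbutanoic acid | CC[C@@H](C)C(=O)O | starting material
13 | (13R)-ent-labda-8(17),14-dien-19-yl (2R)-2-methylbutanoate | C=C1CC[C@@H]2[C@](C)(COC(=O)[C@H](C)CC)CCC[C@@]2(C)[C@@H]1CC[C@@H](C)C=C | intermediate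
14 | C15 alkyl-disiamylborane of 13 | C=C1CC[C@@H]2[C@](C)(COC(=O)[C@H](C)CC)CCC[C@@]2(C)[C@@H]1CC[C@@H](C)CCB(C(C)C(C)C)C(C)C(C)C | intermediate
15 | (13R)-15-hydroxy-ent-labd-8(17)-en-19-yl (2R)-2-methylbutanoate | C=C1CC[C@@H]2[C@](C)(COC(=O)[C@H](C)CC)CCC[C@@]2(C)[C@@H]1CC[C@@H](C)CCO | intermediate
16 | (13R)-15-oxo-ent-labd-8(17)-en-19-yl (2R)-2-methylbutanoate | C=C1CC[C@@H]2[C@](C)(COC(=O)[C@H](C)CC)CCC[C@@]2(C)[C@@H]1CC[C@@H](C)CC=O | intermediate
17 | (13R)-19-[(2R)-2-methylbutanoyloxy]-ent-labd-8(17)-en-15-oic acid, i.e. (3R)-5-[(1R,4aS,5R,8aS)-5,8a-dimethyl-5-{[(2R)-2-methylbutanoyl]oxymethyl}-2-methylidenedecahydronaphthalen-1-yl]-3-methylpentanoic acid | C=C1CC[C@@H]2[C@](C)(COC(=O)[C@H](C)CC)CCC[C@@]2(C)[C@@H]1CC[C@@H](C)CC(=O)O | target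

**Totals**
Total step count: 10. Longest linear sequence: 10 steps (1 → 17).

**Three steps most likely to fail**

Step 3. The γ-keto aldehyde 4, with its free C3-OH, may form hemiketals or aldol products or react incompletely with a reagent made in situ, and a wrong C13 cannot be repaired later. The fallback keeps the exocyclic alkene so that no ketone is ever present. Setting out from 2, KMnO4 in cold aqueous THF (MgSO4 buffer, 0 °C) should attack only the electron-poor, conjugated C12=C13 bond and not the hindered isolated exocyclic alkene, giving 19-(tert-butyldiphenylsilyloxy)-3-hydroxy-13,14,15,16-tetranor-ent-labd-8(17)-en-12-al F1. The crotylboration conditions of step 3 then give, by way of the diisopinocampheylborinate F2, the (12R,13S)-3,12-diol F3. Thiocarbonyldiimidazole/DMAP gives the bis(thiocarbonylimidazolide) F4, and Bu3SnH/AIBN reduces F4 directly to 10, where the route is rejoined; the Wittig step is then not needed.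

Step 6. The C8 ketone is hindered by the C9 side chain and the axial C10 methyl and is enolisable, so the ylide may only deprotonate it. The fallback is a Peterson olefination in two operations. Setting out from 9, Me3SiCH2Li with anhydrous CeCl3 (THF, −78 °C) adds to the ketone without enolising it and gives the β-hydroxysilane (13R)-19-(tert-butyldiphenylsilyloxy)-17-(trimethylsilyl)-ent-labd-14-en-8-ol F5. KH in THF then eliminates F5 to 10, where the route is rejoined.

Step 9. The exocyclic alkene may also be hydroborated, or the vinyl group may be left partly untouched. The fallback tells the two alkenes apart by metathesis instead of hydroboration. Setting out from 13, cross-metathesis with vinylboronic acid pinacol ester (second-generation Hoveyda–Grubbs catalyst, CH2Cl2, 40 °C), to which the hindered 1,1-disubstituted exocyclic alkene is inert, gives the alkenylboronate (13R,14E)-15-(4,4,5,5-tetramethyl-1,3,2-dioxaborolan-2-yl)-ent-labda-8(17),14-dien-19-yl (2R)-2-methylbutanoate F6. NaBO3·4H2O (THF/H2O, rt) oxidises the C–B bond of F6 to the enol and hence to aldehyde 16, where the route is rejoined; 16 is then taken to 17 with NaClO2/NaH2PO4/2-methylbut-2-ene in t-BuOH/H2O.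

**Further compounds**
F1 | step 3 | 19-(tert-butyldiphenylsilyloxy)-3-hydroxy-13,14,15,16-tetranor-ent-labd-8(17)-en-12-al | C=C1CC[C@@H]2[C@](C)(CO[Si](c3ccccc3)(c3ccccc3)C(C)(C)C)[C@H](O)CC[C@@]2(C)[C@@H]1CC=O
F2 | step 3 | C12 diisopinocampheylborinate of F3 | C=C1CC[C@@H]2[C@](C)(CO[Si](c3ccccc3)(c3ccccc3)C(C)(C)C)[C@H](O)CC[C@@]2(C)[C@@H]1C[C@@H](OB([C@@H]3C[C@@H]4C[C@H]([C@H]3C)C4(C)C)[C@@H]3C[C@@H]4C[C@H]([C@H]3C)C4(C)C)[C@@H](C)C=C
F3 | step 3 | (12R,13S)-19-(tert-butyldiphenylsilyloxy)-ent-labda-8(17),14-diene-3,12-diol | C=C1CC[C@@H]2[C@](C)(CO[Si](c3ccccc3)(c3ccccc3)C(C)(C)C)[C@H](O)CC[C@@]2(C)[C@@H]1C[C@@H](O)[C@@H](C)C=C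
F4 | step 3 | 3,12-bis-O-(imidazol-1-ylcarbonothioyl) derivative of F3 | C=C1CC[C@@H]2[C@](C)(CO[Si](c3ccccc3)(c3ccccc3)C(C)(C)C)[C@H](OC(=S)n3ccnc3)CC[C@@]2(C)[C@@H]1C[C@@H](OC(=S)n1ccnc1)[C@@H](C)C=C
F5 | step 6 | (13R)-19-(tert-butyldiphenylsilyloxy)-17-(trimethylsilyl)-ent-labd-14-en-8-ol (either C8 epimer) | C[Si](C)(C)CC1(O)CC[C@@H]2[C@](C)(CO[Si](c3ccccc3)(c3ccccc3)C(C)(C)C)CCC[C@@]2(C)[C@@H]1CC[C@@H](C)C=C
F6 | step 9 | (13R,14E)-15-(4,4,5,5-tetramethyl-1,3,2-dioxaborolan-2-yl)-ent-labda-8(17),14-dien-19-yl (2R)-2-methylbutanoate | C=C1CC[C@@H]2[C@](C)(COC(=O)[C@H](C)CC)CCC[C@@]2(C)[C@@H]1CC[C@@H](C)/C=C/B1OC(C)(C)C(C)(C)O1
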